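**Retrosynthetic overview**
1. The target comes from global deprotection of a protected macrocycle. The 42-membered ring is closed last, at C2=C3, by a domino hydroformylation/HWE olefination between the C4=C5 vinyl group and a C41 phosphonopropionate.
2. C12=C13 and C14–C15 are made in one three-component lithiation–borylation–allylboration (a boron-to-carbon 1,2-metallate shift) joining carbamate fragment A (C4–C12), (Z)-propenyl-9-BBN (C13–C14) and a C15–C46 enal.
3. C29–C33 uses pentan-3-one as a linchpin: an Ipc2BOTf-mediated syn-aldol with a C2-symmetric C23–C29 dialdehyde, a TiCl4-mediated syn-aldol with the C33–C46 aldehyde, then an anti-reduction at C31.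
4. C38=C39 is made by cross-metathesis of a γ-lactone/phosphonate piece (C39–C46) with a syn-diol acetal (C33–C38). C15–C22 is grown on the ketone by anti-diol allylboration, ozonolysis/Wittig, (Z)-crotylboration and cross-metathesis with crotonaldehyde.
5. Ring order: γ-lactone first (step 8), protecting dioxane/dioxolane rings in between, macrolactone last (step 32).

Assumption: C1–C46 follow the target (C1 = macrolactone carbonyl, C46 = γ-lactone carbonyl); allyl-, crotyl- and propenylboranes, the phosphonopropionic acid, the Wittig ylide and protecting-group reagents are treated as reagents, and the facial senses quoted for the catalyst formed from [Ir(cod)Cl]2 and (R)-Cl,MeO-BIPHEP and for Ipc2BOTf are taken by analogy and not independently confirmed.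

**Fragment A (C4–C12)**

Step 1
Reactants: 1 pent-4-en-1-ol
Product: 2 pent-4-en-1-yl N,N-diisopropylcarbamate
Conditions: iPr2NCOCl, Et3N, CH2Cl2, reflux
Reagents that add atoms: N,N-diisopropylcarbamoyl chloride CC(C)N(C(C)C)C(=O)Cl
Why: O-carbamoylation of a primary alcohol; the carbamate later directs the lithiation and is the leaving group of the 1,2-metallate shift.

Step 2
Reactants: 2 pent-4-en-1-yl N,N-diisopropylcarbamate
Product: 3 4-oxobutyl N,N-diisopropylcarbamate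
Conditions: O3, CH2Cl2, -78 °C; PPh3
Reagents that add atoms: ozone [O-][O+]=O
Why: ozonolysis with reductive work-up turns the terminal alkene into the C9 aldehyde.

Step 3
Reactants: 3 4-oxobutyl N,N-diisopropylcarbamate
Product: 4 (4S,5R)-4-hydroxy-5-methylhept-6-en-1-yl N,N-diisopropylcarbamate
Conditions: (E)-crotyl-B(Ipc)2 [(+)-Ipc2B series from (-)-α-pinene; separately prepared], THF, -78 °C; aq. NaOH, H2O2
Reagents that add atoms: (E)-crotyldiisopinocampheylborane C/C=C/CB([C@H]1C[C@H]2C[C@@H]([C@@H]1C)C2(C)C)[C@H]1C[C@H]2C[C@@H]([C@@H]1C)C2(C)C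
Why: Brown crotylboration through a chair transition state; the (E)-crotyl unit gives the C8/C9 anti relationship and the Ipc ligands direct Re-face attack to set C9.

Step 4
Reactants: 4 (4S,5R)-4-hydroxy-5-methylhept-6-en-1-yl N,N-diisopropylcarbamate
Product: 5 (4S,5R)-4-(tert-butyldimethylsilyloxy)-5-methylhept-6-en-1-yl N,N-diisopropylcarbamate
Conditions: TBSOTf, 2,6-lutidine, CH2Cl2, -78 to 0 °C
Reagents that add atoms: tert-butyldimethylsilyl trifluoromethanesulfonate CC(C)(C)[Si](C)(C)OS(=O)(=O)C(F)(F)F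
Why: standard silylation of a secondary alcohol; no stereocentre is touched.

Step 5
Reactants: 5 (4S,5R)-4-(tert-butyldimethylsilyloxy)-5-methylhept-6-en-1-yl N,N-diisopropylcarbamate
Product: 6 (4S,5S)-4-(tert-butyldimethylsilyloxy)-5-methyl-6-oxohexyl N,N-diisopropylcarbamate
Conditions: O3, CH2Cl2, -78 °C; PPh3
Reagents that add atoms: ozone [O-][O+]=O
Why: ozonolysis of the only alkene gives the C7 aldehyde, used crude so the α-methyl centre C8 does not epimerise.

Step 6
Reactants: 6 (4S,5S)-4-(tert-butyldimethylsilyloxy)-5-methyl-6-oxohexyl N,N-diisopropylcarbamate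
Product: 7 C4–C12 homoallylic alcohol [4-(TBS-oxy)-6-hydroxy-5,7-dimethylnon-8-en-1-yl N,N-diisopropylcarbamate; C6 Me/C7 OH syn; C7 OH/C8 Me anti; C8 Me/C9 O anti]
Conditions: (Z)-crotyl-B(Ipc)2 [(+)-Ipc2B series from (-)-α-pinene; separately prepared], THF, -78 °C; aq. NaOH, H2O2
Reagents that add atoms: (Z)-crotyldiisopinocampheylborane C/C=C\CB([C@H]1C[C@H]2C[C@@H]([C@@H]1C)C2(C)C)[C@H]1C[C@H]2C[C@@H]([C@@H]1C)C2(C)C
Why: Brown crotylboration; the (Z)-crotyl unit gives C6/C7 syn, and the reagent-controlled Re-face attack coincides with the anti-Felkin preference of (Z)-crotylboranes for α-methyl aldehydes, so the pairing is matched.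

Step 7
Reactants: 7 C4–C12 homoallylic alcohol
Product: 8 fragment A [4,6-bis(TBS-oxy)-5,7-dimethylnon-8-en-1-yl N,N-diisopropylcarbamate; C6–C9 configured as in the target]
Conditions: TBSOTf, 2,6-lutidine, CH2Cl2, -78 to 0 °C
Reagents that add atoms: tert-butyldimethylsilyl trifluoromethanesulfonate CC(C)(C)[Si](C)(C)OS(=O)(=O)C(F)(F)F
Why: silylation of the hindered C7 alcohol completes the carbamate fragment.

**Lactone/phosphonate piece (C39–C46 plus C1–C2)**

Step 8
Reactants: 9 methyl 4-oxobutanoate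
Product: 11 (S)-5-[(R)-but-3-en-2-yl]dihydrofuran-2(3H)-one, via hydroxy ester 10 (not isolated)
Conditions: (E)-crotyl-B(Ipc)2 [(+)-Ipc2B series from (-)-α-pinene], THF, -78 °C; H2O2, pH 7 buffer; PPTS (cat.), PhH, 50 °C
Reagents that add atoms: (E)-crotyldiisopinocampheylborane C/C=C/CB([C@H]1C[C@H]2C[C@@H]([C@@H]1C)C2(C)C)[C@H]1C[C@H]2C[C@@H]([C@@H]1C)C2(C)C
Why: Brown crotylboration (Re-face attack, anti) sets C43 and C42, and the γ-hydroxy ester lactonises under mild acid to form the γ-lactone ring.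

Step 9
Reactants: 11 (S)-5-[(R)-but-3-en-2-yl]dihydrofuran-2(3H)-one
Product: 12 (S)-2-[(S)-5-oxotetrahydrofuran-2-yl]propanal
Conditions: O3, CH2Cl2, -78 °C; PPh3
Reagents that add atoms: ozone [O-][O+]=O
Why: ozonolysis gives the C41 aldehyde, carried on crude to avoid epimerisation at C42.

Step 10
Reactants: 12 (S)-2-[(S)-5-oxotetrahydrofuran-2-yl]propanal
Product: 13 (S)-5-[(2R,3S)-3-hydroxyhex-5-en-2-yl]dihydrofuran-2(3H)-one
Conditions: (-)-Ipc2B(allyl) [from (+)-α-pinene], Et2O, -78 °C; H2O2, pH 7 buffer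
Reagents that add atoms: (-)-B-allyldiisopinocampheylborane C=CCB([C@@H]1C[C@@H]2C[C@H]([C@H]1C)C2(C)C)[C@@H]1C[C@@H]2C[C@H]([C@H]1C)C2(C)C
Why: Brown allylboration; Si-face attack sets C41 syn to the C42 methyl, which is also the Felkin product, and the lactone is inert to the allylborane.

Step 11
Reactants: 13 (S)-5-[(2R,3S)-3-hydroxyhex-5-en-2-yl]dihydrofuran-2(3H)-one
Product: 14 2-(diethoxyphosphoryl)propanoate ester of 13 at the C41 oxygen (epimeric at the phosphonate carbon)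
Conditions: 2-(diethoxyphosphoryl)propanoic acid, DCC, DMAP (cat.), CH2Cl2, 0 °C to rt
Reagents that add atoms: 2-(diethoxyphosphoryl)propanoic acid CCOP(=O)(OCC)C(C)C(=O)O
Why: Steglich esterification puts C1, C2 and the C2 methyl on the C41 oxygen early, so C41 never needs a protecting group.

**Acetal piece (C33–C38) and its union with the lactone**

Step 12
Reactants: 15 acrolein
Product: 16 (S)-hexa-1,5-dien-3-ol
Conditions: (-)-Ipc2B(allyl) [from (+)-α-pinene], Et2O, -100 to -78 °C; aq. NaOH, H2O2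
Reagents that add atoms: (-)-B-allyldiisopinocampheylborane C=CCB([C@@H]1C[C@@H]2C[C@H]([C@H]1C)C2(C)C)[C@@H]1C[C@@H]2C[C@H]([C@H]1C)C2(C)C
Why: Brown allylboration by 1,2-addition to the enal; Si-face attack sets C37.

Step 13
Reactants: 16 (S)-hexa-1,5-dien-3-ol; 17 methyl acrylate
Product: 18 methyl (2E,5S)-5-hydroxyhepta-2,6-dienoate
Conditions: second-generation Hoveyda–Grubbs catalyst RuCl2(H2IMes)(=CH-C6H4-2-OiPr) (2 mol%), CH2Cl2, 40 °C
Reagents that add atoms: none
Why: olefin cross-metathesis; the unhindered allyl terminus reacts with the acrylate far faster than the vinyl carbinol, and the enoate forms with E geometry.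

Step 14
Reactants: 18 methyl (2E,5S)-5-hydroxyhepta-2,6-dienoate
Product: 19 methyl 2-[(2S,4R,6S)-2-(4-methoxyphenyl)-6-vinyl-1,3-dioxan-4-yl]acetate
Conditions: 4-MeOC6H4CHO, KOtBu (3 × 0.1 equiv), THF, 0 °C
Reagents that add atoms: 4-methoxybenzaldehyde COc1ccc(C=O)cc1
Why: Evans hemiacetal/oxa-Michael addition; the reversible conjugate addition of the hemiacetal alkoxide gives the all-equatorial 1,3-dioxane under thermodynamic control, setting C35 syn to C37.

Step 15
Reactants: 19 methyl 2-[(2S,4R,6S)-2-(4-methoxyphenyl)-6-vinyl-1,3-dioxan-4-yl]acetate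
Product: 20 2-[(2S,4R,6S)-2-(4-methoxyphenyl)-6-vinyl-1,3-dioxan-4-yl]acetaldehyde
Conditions: iBu2AlH (1.1 equiv), CH2Cl2, -78 °C; aq. KNaC4H4O6
Reagents that add atoms: none
Why: low-temperature partial reduction of the ester to the C33 aldehyde; the acetal is untouched at -78 °C.

Step 16
Reactants: 20 2-[(2S,4R,6S)-2-(4-methoxyphenyl)-6-vinyl-1,3-dioxan-4-yl]acetaldehyde; 14 phosphonopropionate ester of 13
Product: 21 C33–C46 aldehyde [PMP acetal on O35/O37; (E)-C38=C39; C41 phosphonopropionate; γ-lactone]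
Conditions: 14 (2 equiv), second-generation Hoveyda–Grubbs catalyst RuCl2(H2IMes)(=CH-C6H4-2-OiPr) (5 mol%), CH2Cl2, 40 °C
Reagents that add atoms: none
Why: cross-metathesis of the reactive allyl terminus of 14 (in excess) with the hindered allylic-oxygenated vinyl group of 20 forms the (E)-C38=C39 alkene selectively.

**Ketone piece (C17–C32)**

Step 17
Reactants: 22 propane-1,3-diol; 23 allyl acetate
Product: 24 (4R,6R)-nona-1,8-diene-4,6-diol
Conditions: 23 (10 equiv), [Ir(cod)Cl]2 (5 mol%), (R)-Cl,MeO-BIPHEP (10 mol%), 4-chloro-3-nitrobenzoic acid (20 mol%), Cs2CO3 (40 mol%), 1,4-dioxane, 90 °C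
Reagents that add atoms: allyl acetate (second molecule) C=CCOC(C)=O
Why: Krische two-directional transfer-hydrogenative carbonyl allylation; the diol is dehydrogenated one terminus at a time and each transient aldehyde is allylated under catalyst control, so two molecules of allyl acetate are incorporated (one as reactant 23, the second as the reagent listed) and the C2-symmetric anti diol (C25, C27) forms with very high ee.

Step 18
Reactants: 24 (4R,6R)-nona-1,8-diene-4,6-diol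
Product: 25 (4R,6R)-4,6-diallyl-2,2-dimethyl-1,3-dioxane
Conditions: Me2C(OMe)2, PPTS (cat.), CH2Cl2, rt
Reagents that add atoms: 2,2-dimethoxypropane COC(C)(C)OC
Why: acetonide formation on the anti-1,3-diol.

Step 19
Reactants: 25 (4R,6R)-4,6-diallyl-2,2-dimethyl-1,3-dioxane
Product: 26 2,2'-[(4S,6S)-2,2-dimethyl-1,3-dioxane-4,6-diyl]diacetaldehyde
Conditions: O3, CH2Cl2, -78 °C; PPh3
Reagents that add atoms: ozone [O-][O+]=O
Why: double ozonolysis gives the C2-symmetric C23/C29 dialdehyde, whose two formyl groups are homotopic.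

Step 20
Reactants: 27 pentan-3-one; 26 2,2'-[(4S,6S)-2,2-dimethyl-1,3-dioxane-4,6-diyl]diacetaldehyde
Product: 28 C23–C32 mono-aldol [C23 aldehyde; C25/C27 acetonide; C29 OH syn to C30 Me; ethyl ketone at C31]
Conditions: 27, (+)-Ipc2BOTf, iPr2NEt, CH2Cl2, -78 °C; then 26 (3 equiv, excess recovered), -78 to -20 °C; H2O2, MeOH, pH 7 buffer
Reagents that add atoms: none
Why: Paterson boron aldol; the (Z)-enol diisopinocampheylborinate adds through a chair transition state to one of the two homotopic formyl groups, giving the syn aldol with C29 and C30 set by the Ipc ligands, and the minor diastereomer is separable.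

Step 21
Reactants: 28 C23–C32 mono-aldol
Product: 29 C29 TBS ether of 28
Conditions: TBSOTf, 2,6-lutidine, CH2Cl2, -78 °C
Reagents that add atoms: tert-butyldimethylsilyl trifluoromethanesulfonate CC(C)(C)[Si](C)(C)OS(=O)(=O)C(F)(F)F
Why: silylation of the β-hydroxy ketone blocks retro-aldol and frees the ketone for later enolisation.

Step 22
Reactants: 29 C29 TBS ether of 28
Product: 31 C21–C32 anti-diol [C22 OH/C23 OH anti; terminal vinyl at C21], via allylic boronate 30 (not isolated)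
Conditions: (E)-(CH2)3O2B-CH=CH-CH2-B(Ipc)2 [(+)-Ipc2B series; separately prepared], Et2O, -78 °C; then H2O2, aq. NaHCO3
Reagents that add atoms: B-[(E)-3-(1,3,2-dioxaborinan-2-yl)allyl]diisopinocampheylborane B1(OCCCO1)/C=C/CB([C@H]2C[C@H]3C[C@@H]([C@@H]2C)C3(C)C)[C@H]2C[C@H]3C[C@@H]([C@@H]2C)C3(C)C; hydrogen peroxide OO
Why: Brown γ-borylallylboration then C–B oxidation; the (E)-γ-boryl reagent gives the anti relationship through the chair transition state, the Ipc ligands fix C23 by Re-face attack, oxidation with retention installs the C22 hydroxyl, and the ketone is left alone.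

Step 23
Reactants: 31 C21–C32 anti-diol
Product: 32 bis-acetonide [cis-dioxolane on O22/O23; trans-dioxane on O25/O27]
Conditions: Me2C(OMe)2, PPTS (cat.), CH2Cl2, rt
Reagents that add atoms: 2,2-dimethoxypropane COC(C)(C)OC
Why: acetonide formation on the 1,2-diol.

Step 24
Reactants: 32 bis-acetonide
Product: 34 C19–C32 (E)-2-methyl enal, via dioxolane aldehyde 33 (not isolated)
Conditions: O3, CH2Cl2, -78 °C; PPh3; then Ph3P=C(Me)CHO (1.5 equiv), PhMe, 60 °C
Reagents that add atoms: 2-(triphenylphosphoranylidene)propanal CC(C=O)=P(c1ccccc1)(c1ccccc1)c1ccccc1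
Why: one-pot ozonolysis/Wittig olefination; the stabilised formyl ylide gives the (E)-trisubstituted enal (C20=C21), ignores the ketone and does not epimerise the α-alkoxy aldehyde.

Step 25
Reactants: 34 C19–C32 (E)-2-methyl enal
Product: 35 C17–C32 allylic alcohol [C18 Me/C19 OH syn; terminal vinyl at C17]
Conditions: (Z)-crotyl-B(Ipc)2 [(-)-Ipc2B series from (+)-α-pinene; separately prepared], THF, -78 °C; H2O2, pH 7 buffer
Reagents that add atoms: (Z)-crotyldiisopinocampheylborane C/C=C\CB([C@@H]1C[C@@H]2C[C@H]([C@H]1C)C2(C)C)[C@@H]1C[C@@H]2C[C@H]([C@H]1C)C2(C)C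
Why: Brown crotylboration by 1,2-addition to the enal; the (Z)-crotyl unit gives C18/C19 syn and Si-face attack sets C19.

Step 26
Reactants: 35 C17–C32 allylic alcohol
Product: 36 C17–C32 ethyl ketone [C19 OTBS; C22/C23 and C25/C27 acetonides; C29 OTBS; ketone at C31]
Conditions: TBSOTf, 2,6-lutidine, CH2Cl2, -78 °C
Reagents that add atoms: tert-butyldimethylsilyl trifluoromethanesulfonate CC(C)(C)[Si](C)(C)OS(=O)(=O)C(F)(F)F
Why: silylation of the allylic alcohol before the TiCl4-mediated aldol.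

**Assembly**

Step 27
Reactants: 36 C17–C32 ethyl ketone; 21 C33–C46 aldehyde
Product: 37 C17–C46 β-hydroxy ketone [C32 Me and C33 OH syn; C30 Me/C32 Me syn]
Conditions: 36, TiCl4 (1.05 equiv), iPr2NEt, CH2Cl2, -78 °C; then 21, -78 °C
Reagents that add atoms: none
Why: Evans-type chlorotitanium (Z)-enolate aldol; enolisation occurs on the ethyl side before the aldehyde is added, the closed transition state gives the syn aldol, and the α'-stereocentre C30 directs the enolate face to the syn–syn adduct, setting C32 and C33 and joining the two halves.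

Step 28
Reactants: 37 C17–C46 β-hydroxy ketone
Product: 38 C31,C33-anti diol
Conditions: Me4NBH(OAc)3, MeCN/AcOH, -25 °C
Reagents that add atoms: none
Why: Evans–Saksena reduction; intramolecular hydride delivery from the C33-bound acetoxyborohydride gives the 1,3-anti diol and sets C31.

Step 29
Reactants: 38 C31,C33-anti diol
Product: 39 C17–C46 tris-acetonide [new trans-dioxane on O31/O33]
Conditions: Me2C(OMe)2, PPTS (cat.), CH2Cl2, 0 °C
Reagents that add atoms: 2,2-dimethoxypropane COC(C)(C)OC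
Why: acetonide formation removes the free hydroxyls that would protonate the allylborane in step 31.

Step 30
Reactants: 39 C17–C46 tris-acetonide; 40 (E)-crotonaldehyde
Product: 41 C15–C46 (E)-enal
Conditions: 40 (10 equiv), second-generation Hoveyda–Grubbs catalyst RuCl2(H2IMes)(=CH-C6H4-2-OiPr) (10 mol%), CH2Cl2, 40 °C
Reagents that add atoms: none
Why: cross-metathesis of the only terminal alkene with crotonaldehyde gives the (E)-enal (C15–C17); the internal and trisubstituted alkenes are much less reactive.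

Step 31
Reactants: 8 fragment A; 41 C15–C46 (E)-enal
Product: 45 C4–C46 seco-phosphonate [(E)-C12=C13; C14 Me/C15 OH syn; free C15 OH], via lithiated carbamate 42 (not isolated), via boronate complex 43 (not isolated), via allylic borane 44 (not isolated)
Conditions: 8 (1.5 equiv), s-BuLi, (-)-sparteine, Et2O, -78 °C; B-[(Z)-prop-1-enyl]-9-BBN, -78 °C; then 41, -78 to -40 °C; ethanolamine work-up
Reagents that add atoms: B-[(Z)-prop-1-en-1-yl]-9-borabicyclo[3.3.1]nonane C/C=C\B1C2CCCC1CCC2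
Why: lithiation–borylation–allylboration; sparteine-directed deprotonation gives the (S)-α-lithio carbamate, borylation with retention gives the boronate, the 1,2-metallate shift of the propenyl group from boron to C12 with inversion expels the carbamate and forms C12–C13, and the resulting (R)-allylic borane adds to the enal through a chair (C12 substituent equatorial to avoid allylic strain with the Z-methyl, which is axial), transferring chirality to C14/C15 (syn) and forming the (E)-C12=C13 alkene.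

Step 32
Reactants: 45 C4–C46 seco-phosphonate
Product: 47 protected macrolactone [42-membered ring; (E)-C2=C3], via formyl phosphonate 46 (not isolated)
Conditions: Rh(acac)(CO)2 (5 mol%), BiPhePhos (10 mol%), CO/H2 (1:1, 10 bar), K2CO3, 18-crown-6, PhMe, 65 °C, 1 mM
Reagents that add atoms: carbon monoxide [C-]#[O+]
Why: Proposed new method: linear-selective hydroformylation of the single terminal alkene by the Rh(acac)(CO)2/BiPhePhos catalyst supplies C3 as an aldehyde slowly and at low stationary concentration, and carbonate/crown-ether HWE conditions trap it intramolecularly as the (E)-2-methyl enoate, so the catalytic step acts as a built-in slow addition that favours ring closure over oligomerisation; the closest known chemistry is intermolecular tandem hydroformylation/Wittig olefination and stepwise macrocyclic HWE olefination.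

Step 33
Reactants: 47 protected macrolactone
Product: 48 target macrolide CNP0335149.1
Conditions: aq. HF (48%), MeCN/H2O, 0 °C to rt
Reagents that add atoms: none
Why: global acidic deprotection; HF cleaves the four silyl ethers and the aqueous acid hydrolyses the three acetonides and the p-methoxybenzylidene acetal while both lactones and all alkenes survive.

**Compound list**

1 | pent-4-en-1-ol | C=CCCCO | starting material
2 | pent-4-en-1-yl N,N-diisopropylcarbamate | C=CCCCOC(=O)N(C(C)C)C(C)C | intermediate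
3 | 4-oxobutyl N,N-diisopropylcarbamate | O=CCCCOC(=O)N(C(C)C)C(C)C | intermediate
4 | (4S,5R)-4-hydroxy-5-methylhept-6-en-1-yl N,N-diisopropylcarbamate | C=C[C@@H](C)[C@@H](O)CCCOC(=O)N(C(C)C)C(C)C | intermediate
5 | (4S,5R)-4-(tert-butyldimethylsilyloxy)-5-methylhept-6-en-1-yl N,N-diisopropylcarbamate | C=C[C@@H](C)[C@@H](O[Si](C)(C)C(C)(C)C)CCCOC(=O)N(C(C)C)C(C)C | intermediate
6 | (4S,5S)-4-(tert-butyldimethylsilyloxy)-5-methyl-6-oxohexyl N,N-diisopropylcarbamate | O=C[C@@H](C)[C@@H](O[Si](C)(C)C(C)(C)C)CCCOC(=O)N(C(C)C)C(C)C | intermediate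
7 | C4–C12 homoallylic alcohol: 4-(TBS-oxy)-6-hydroxy-5,7-dimethylnon-8-en-1-yl N,N-diisopropylcarbamate (C6/C7 syn; C7/C8 anti; C8/C9 anti) | C=C[C@H](C)[C@@H](O)[C@@H](C)[C@@H](O[Si](C)(C)C(C)(C)C)CCCOC(=O)N(C(C)C)C(C)C | intermediate
8 | fragment A: 4,6-bis(TBS-oxy)-5,7-dimethylnon-8-en-1-yl N,N-diisopropylcarbamate (C6–C9 as in the target) | C=C[C@H](C)[C@@H](O[Si](C)(C)C(C)(C)C)[C@@H](C)[C@@H](O[Si](C)(C)C(C)(C)C)CCCOC(=O)N(C(C)C)C(C)C | intermediate
9 | methyl 4-oxobutanoate | COC(=O)CCC=O | starting material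
10 | methyl (4S,5R)-4-hydroxy-5-methylhept-6-enoate | C=C[C@@H](C)[C@@H](O)CCC(=O)OC | intermediate (not isolated)
11 | (S)-5-[(R)-but-3-en-2-yl]dihydrofuran-2(3H)-one | C=C[C@@H](C)[C@@H]1CCC(=O)O1 | intermediate
12 | (S)-2-[(S)-5-oxotetrahydrofuran-2-yl]propanal | O=C[C@@H](C)[C@@H]1CCC(=O)O1 | intermediate
13 | (S)-5-[(2R,3S)-3-hydroxyhex-5-en-2-yl]dihydrofuran-2(3H)-one | C=CC[C@@H]([C@@H](C)[C@@H]1CCC(=O)O1)O | intermediate
14 | 2-(diethoxyphosphoryl)propanoate ester of 13 (C39–C46 plus C1–C2; epimeric at the phosphonate carbon) | C=CC[C@@H]([C@@H](C)[C@@H]1CCC(=O)O1)OC(=O)C(C)P(=O)(OCC)OCC | intermediate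
15 | acrolein | C=CC=O | starting material
16 | (S)-hexa-1,5-dien-3-ol | C=CC[C@H](O)C=C | intermediate
17 | methyl acrylate | C=CC(=O)OC | starting material
18 | methyl (2E,5S)-5-hydroxyhepta-2,6-dienoate | COC(=O)/C=C/C[C@H](O)C=C | intermediate
19 | methyl 2-[(2S,4R,6S)-2-(4-methoxyphenyl)-6-vinyl-1,3-dioxan-4-yl]acetate (all-cis) | COC(=O)C[C@H]1C[C@@H](C=C)O[C@@H](c2ccc(OC)cc2)O1 | intermediate
20 | 2-[(2S,4R,6S)-2-(4-methoxyphenyl)-6-vinyl-1,3-dioxan-4-yl]acetaldehyde | O=CC[C@H]1C[C@@H](C=C)O[C@@H](c2ccc(OC)cc2)O1 | intermediate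
21 | C33–C46 aldehyde: PMP acetal on O35/O37; (E)-C38=C39; C41 phosphonopropionate; γ-lactone; stereocentres as in the target | O=CC[C@H]1C[C@@H](/C=C/C[C@@H]([C@@H](C)[C@@H]3CCC(=O)O3)OC(=O)C(C)P(=O)(OCC)OCC)O[C@@H](c2ccc(OC)cc2)O1 | intermediate
22 | propane-1,3-diol | OCCCO | starting material
23 | allyl acetate | C=CCOC(C)=O | starting material
24 | (4R,6R)-nona-1,8-diene-4,6-diol | C=CC[C@@H](O)C[C@H](O)CC=C | intermediate
25 | (4R,6R)-4,6-diallyl-2,2-dimethyl-1,3-dioxane | C=CC[C@@H]1C[C@@H](CC=C)OC(C)(C)O1 | intermediate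
26 | 2,2'-[(4S,6S)-2,2-dimethyl-1,3-dioxane-4,6-diyl]diacetaldehyde | O=CC[C@@H]1C[C@@H](CC=O)OC(C)(C)O1 | intermediate
27 | pentan-3-one | CCC(=O)CC | starting material
28 | C23–C32 mono-aldol: C23 aldehyde; C25/C27 acetonide; C29 OH syn to C30 Me; C31 ethyl ketone | O=CC[C@@H]1C[C@@H](C[C@H](O)[C@@H](C)C(=O)CC)OC(C)(C)O1 | intermediate
29 | C29 TBS ether of 28 | O=CC[C@@H]1C[C@@H](C[C@H](O[Si](C)(C)C(C)(C)C)[C@@H](C)C(=O)CC)OC(C)(C)O1 | intermediate
30 | allylic boronate: C22 dioxaborinanyl and C23 O-B(Ipc)2 adduct of 29 | C=C[C@@H](B2OCCCO2)[C@@H](OB([C@H]3C[C@H]4C[C@@H]([C@@H]3C)C4(C)C)[C@H]3C[C@H]4C[C@@H]([C@@H]3C)C4(C)C)C[C@@H]1C[C@@H](C[C@H](O[Si](C)(C)C(C)(C)C)[C@@H](C)C(=O)CC)OC(C)(C)O1 | intermediate (not isolated)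
31 | C21–C32 anti-diol: C21 vinyl; C22 OH/C23 OH anti; C25/C27 acetonide; C29 OTBS; C31 ketone | C=C[C@@H](O)[C@@H](O)C[C@@H]1C[C@@H](C[C@H](O[Si](C)(C)C(C)(C)C)[C@@H](C)C(=O)CC)OC(C)(C)O1 | intermediate
32 | bis-acetonide of 31 (cis-dioxolane on O22/O23) | C=C[C@H]2OC(C)(C)O[C@H]2C[C@@H]1C[C@@H](C[C@H](O[Si](C)(C)C(C)(C)C)[C@@H](C)C(=O)CC)OC(C)(C)O1 | intermediate
33 | dioxolane aldehyde (C21 aldehyde) | O=C[C@H]2OC(C)(C)O[C@H]2C[C@@H]1C[C@@H](C[C@H](O[Si](C)(C)C(C)(C)C)[C@@H](C)C(=O)CC)OC(C)(C)O1 | intermediate (not isolated)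
34 | C19–C32 (E)-2-methyl enal | O=C/C(C)=C/[C@H]2OC(C)(C)O[C@H]2C[C@@H]1C[C@@H](C[C@H](O[Si](C)(C)C(C)(C)C)[C@@H](C)C(=O)CC)OC(C)(C)O1 | intermediate
35 | C17–C32 allylic alcohol: C17 vinyl; C18 Me/C19 OH syn | C=C[C@@H](C)[C@H](O)/C(C)=C/[C@H]2OC(C)(C)O[C@H]2C[C@@H]1C[C@@H](C[C@H](O[Si](C)(C)C(C)(C)C)[C@@H](C)C(=O)CC)OC(C)(C)O1 | intermediate
36 | C17–C32 ethyl ketone: C19 OTBS; (E)-C20=C21; C22/C23 and C25/C27 acetonides; C29 OTBS; C31 ketone; stereocentres as in the target | C=C[C@@H](C)[C@H](O[Si](C)(C)C(C)(C)C)/C(C)=C/[C@H]2OC(C)(C)O[C@H]2C[C@@H]1C[C@@H](C[C@H](O[Si](C)(C)C(C)(C)C)[C@@H](C)C(=O)CC)OC(C)(C)O1 | intermediate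
37 | C17–C46 β-hydroxy ketone: C31 ketone; C32 Me/C33 OH syn; C30 Me/C32 Me syn | C=C[C@@H](C)[C@H](O[Si](C)(C)C(C)(C)C)/C(C)=C/[C@H]2OC(C)(C)O[C@H]2C[C@@H]1C[C@@H](C[C@H](O[Si](C)(C)C(C)(C)C)[C@@H](C)C(=O)[C@@H](C)[C@H](O)C[C@H]3C[C@@H](/C=C/C[C@@H]([C@@H](C)[C@@H]4CCC(=O)O4)OC(=O)C(C)P(=O)(OCC)OCC)O[C@@H](c5ccc(OC)cc5)O3)OC(C)(C)O1 | intermediate
38 | C31,C33-anti diol from 37 | C=C[C@@H](C)[C@H](O[Si](C)(C)C(C)(C)C)/C(C)=C/[C@H]2OC(C)(C)O[C@H]2C[C@@H]1C[C@@H](C[C@H](O[Si](C)(C)C(C)(C)C)[C@@H](C)[C@@H](O)[C@@H](C)[C@H](O)C[C@H]3C[C@@H](/C=C/C[C@@H]([C@@H](C)[C@@H]4CCC(=O)O4)OC(=O)C(C)P(=O)(OCC)OCC)O[C@@H](c5ccc(OC)cc5)O3)OC(C)(C)O1 | intermediate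
39 | C17–C46 tris-acetonide (trans-dioxane on O31/O33) | C=C[C@@H](C)[C@H](O[Si](C)(C)C(C)(C)C)/C(C)=C/[C@H]2OC(C)(C)O[C@H]2C[C@@H]1C[C@@H](C[C@H](O[Si](C)(C)C(C)(C)C)[C@@H](C)[C@@H]6[C@@H](C)[C@@H](C[C@H]3C[C@@H](/C=C/C[C@@H]([C@@H](C)[C@@H]4CCC(=O)O4)OC(=O)C(C)P(=O)(OCC)OCC)O[C@@H](c5ccc(OC)cc5)O3)OC(C)(C)O6)OC(C)(C)O1 | intermediate
40 | (E)-crotonaldehyde | C/C=C/C=O | starting material
41 | C15–C46 (E)-enal | O=C/C=C/[C@@H](C)[C@H](O[Si](C)(C)C(C)(C)C)/C(C)=C/[C@H]2OC(C)(C)O[C@H]2C[C@@H]1C[C@@H](C[C@H](O[Si](C)(C)C(C)(C)C)[C@@H](C)[C@@H]6[C@@H](C)[C@@H](C[C@H]3C[C@@H](/C=C/C[C@@H]([C@@H](C)[C@@H]4CCC(=O)O4)OC(=O)C(C)P(=O)(OCC)OCC)O[C@@H](c5ccc(OC)cc5)O3)OC(C)(C)O6)OC(C)(C)O1 | intermediate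
42 | (S)-α-lithio carbamate of 8 at C12 (sparteine complex) | C=C[C@H](C)[C@@H](O[Si](C)(C)C(C)(C)C)[C@@H](C)[C@@H](O[Si](C)(C)C(C)(C)C)CC[C@H]([Li])OC(=O)N(C(C)C)C(C)C | intermediate (not isolated)
43 | lithium boronate complex: C12 bonded to the 9-BBN boron that also carries the (Z)-propenyl group | C=C[C@H](C)[C@@H](O[Si](C)(C)C(C)(C)C)[C@@H](C)[C@@H](O[Si](C)(C)C(C)(C)C)CC[C@H]([B-]1(/C=C\C)C2CCCC1CCC2)OC(=O)N(C(C)C)C(C)C.[Li+] | intermediate (not isolated)
44 | (R)-α-substituted (Z)-crotyl-9-BBN (boron on C12; C13=C14 Z) | C=C[C@H](C)[C@@H](O[Si](C)(C)C(C)(C)C)[C@@H](C)[C@@H](O[Si](C)(C)C(C)(C)C)CC[C@H](/C=C\C)B1C2CCCC1CCC2 | intermediate (not isolated)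
45 | C4–C46 seco-phosphonate: C4=C5 vinyl; C7 and C9 OTBS; (E)-C12=C13; free C15 OH syn to C14 Me; remainder as in 41 | C=C[C@H](C)[C@@H](O[Si](C)(C)C(C)(C)C)[C@@H](C)[C@@H](O[Si](C)(C)C(C)(C)C)CC/C=C/[C@@H](C)[C@H](O)/C=C/[C@@H](C)[C@H](O[Si](C)(C)C(C)(C)C)/C(C)=C/[C@H]2OC(C)(C)O[C@H]2C[C@@H]1C[C@@H](C[C@H](O[Si](C)(C)C(C)(C)C)[C@@H](C)[C@@H]6[C@@H](C)[C@@H](C[C@H]3C[C@@H](/C=C/C[C@@H]([C@@H](C)[C@@H]4CCC(=O)O4)OC(=O)C(C)P(=O)(OCC)OCC)O[C@@H](c5ccc(OC)cc5)O3)OC(C)(C)O6)OC(C)(C)O1 | intermediate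
46 | C3 formyl phosphonate (linear aldehyde from 45) | O=CCC[C@H](C)[C@@H](O[Si](C)(C)C(C)(C)C)[C@@H](C)[C@@H](O[Si](C)(C)C(C)(C)C)CC/C=C/[C@@H](C)[C@H](O)/C=C/[C@@H](C)[C@H](O[Si](C)(C)C(C)(C)C)/C(C)=C/[C@H]2OC(C)(C)O[C@H]2C[C@@H]1C[C@@H](C[C@H](O[Si](C)(C)C(C)(C)C)[C@@H](C)[C@@H]6[C@@H](C)[C@@H](C[C@H]3C[C@@H](/C=C/C[C@@H]([C@@H](C)[C@@H]4CCC(=O)O4)OC(=O)C(C)P(=O)(OCC)OCC)O[C@@H](c5ccc(OC)cc5)O3)OC(C)(C)O6)OC(C)(C)O1 | intermediate (not isolated)
47 | protected macrolactone: TBS on O7, O9, O19, O29; acetonides on O22/O23, O25/O27, O31/O33; PMP acetal on O35/O37; free C15 OH | C/C1=C\CC[C@H](C)[C@@H](O[Si](C)(C)C(C)(C)C)[C@@H](C)[C@@H](O[Si](C)(C)C(C)(C)C)CC/C=C/[C@@H](C)[C@H](O)/C=C/[C@@H](C)[C@H](O[Si](C)(C)C(C)(C)C)/C(C)=C/[C@H]2OC(C)(C)O[C@H]2C[C@@H]3C[C@@H](C[C@H](O[Si](C)(C)C(C)(C)C)[C@@H](C)[C@@H]4[C@@H](C)[C@@H](C[C@H]5C[C@@H](/C=C/C[C@@H]([C@@H](C)[C@@H]6CCC(=O)O6)OC1=O)O[C@@H](c7ccc(OC)cc7)O5)OC(C)(C)O4)OC(C)(C)O3 | intermediate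
48 | target macrolide CNP0335149.1 | C/C1=C\CC[C@H](C)[C@@H](O)[C@@H](C)[C@@H](O)CC/C=C/[C@@H](C)[C@H](O)/C=C/[C@@H](C)[C@H](O)/C(C)=C/[C@@H](O)[C@@H](O)C[C@@H](O)C[C@H](O)C[C@H](O)[C@@H](C)[C@@H](O)[C@@H](C)[C@H](O)C[C@H](O)C[C@H](O)/C=C/C[C@@H]([C@@H](C)[C@@H]2CCC(=O)O2)OC1=O | target

**Totals and risk**

Total step count: 33. Longest linear sequence: 17 steps (steps 17–33, from propane-1,3-diol).

The three steps most likely to fail:

Step 32 (the proposed new step). The domino process may stall, the base may interfere with the catalyst formed from Rh(acac)(CO)2, or oligomers may form. The fallback separates the two events using known chemistry. It sets out from 45: hydroformylation alone (Rh(acac)(CO)2, BiPhePhos, CO/H2, toluene, 60 °C, no base) gives the formyl phosphonate 46, which is now isolated. Slow addition of 46 to LiCl and DBU in MeCN (Masamune–Roush HWE, about 0.5 mM) closes the ring, and the route is rejoined at 47. This fallback makes no compound outside the list (none, F0).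

Step 27. The chlorotitanium enolate may give poor facial control, or TiCl4 may open the acetonides or the p-methoxybenzylidene acetal. The fallback replaces substrate control under a Lewis acid by reagent control under boron. It sets out from 36: (-)-Ipc2BOTf and iPr2NEt in CH2Cl2 at -78 °C give the (Z)-enol diisopinocampheylborinate F1, which adds to aldehyde 21 in a Paterson aldol; buffered H2O2 work-up returns to the route at 37.

Step 31. The allylic 9-BBN borane may undergo 1,3-borotropic shift, or the lithiated carbamate may be consumed before borylation. The fallback uses an isolable boronic ester in place of the in-situ borane. It sets out from 8: s-BuLi/(-)-sparteine, then (Z)-prop-1-enylboronic acid pinacol ester, then MgBr2·OEt2 with warming (the same 1,2-shift) give the α-substituted (Z)-crotyl pinacol boronate F2, which is purified. Treatment of F2 with n-BuLi and then (CF3CO)2O forms the reactive borinic ester, which adds to enal 41 at -78 °C with the same E/syn outcome, rejoining the route at 45.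

**Further compounds**

F1 | step 27 | (Z)-enol diisopinocampheylborinate of ketone 36 (C31 O-B(Ipc)2; C31=C32 Z; (-)-Ipc groups) | C=C[C@@H](C)[C@H](O[Si](C)(C)C(C)(C)C)/C(C)=C/[C@H]2OC(C)(C)O[C@H]2C[C@@H]1C[C@@H](C[C@H](O[Si](C)(C)C(C)(C)C)[C@@H](C)/C(OB([C@@H]3C[C@@H]4C[C@H]([C@H]3C)C4(C)C)[C@@H]3C[C@@H]4C[C@H]([C@H]3C)C4(C)C)=C/C)OC(C)(C)O1
F2 | step 31 | (R)-α-substituted (Z)-crotyl pinacol boronate of fragment A (Bpin on C12) | C=C[C@H](C)[C@@H](O[Si](C)(C)C(C)(C)C)[C@@H](C)[C@@H](O[Si](C)(C)C(C)(C)C)CC[C@H](/C=C\C)B1OC(C)(C)C(C)(C)O1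
F0 | step 32 | none | none
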